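**Numbering used throughout:** 1 succinic anhydride, 2 (+)-menthol, 3 half ester, 4 di-(+)-menthyl succinate, 5 bis(chloromethyl) ether, 6 bis-enolate, 7 monoalkylated enolate, 8 tetrahydrofuran diester, 9 diol, 10 monotosylate, 11 ditosylate, 12 4-bromo-1,2-dimethoxybenzene, 13 aryl Grignard reagent, 14 monoarylated tosylate, 15 target.

## Analysis of the target

The target 15 is a single tetrahydrofuran ring (O1, C2, C3, C4, C5) that carries a 3,4-dimethoxybenzyl group on C3 and on C4; the only other rings are the two veratryl arenes. C3 and C4 are the only stereocentres, both S, with the benzyl groups trans. A twofold axis runs through O1 and the midpoint of the C3–C4 bond, so the two halves are identical and only one absolute sense and the trans relation have to be set. The functional groups are robust: four aryl methyl ethers and one dialkyl ether tolerate bases, hydrides and organometallic reagents. The electron-rich arenes, however, are easily attacked by electrophiles and oxidants, and a benzylic cation would be trapped by the neighbouring arene, so strongly acidic or oxidising steps are best kept away once the arenes are in place. The difficulty is that C3 and C4 are plain methines flanked by CH2O, CH2Ar and each other, with no activating group left in the final structure. Their configuration must therefore be set while they still carry a function and then be carried through defunctionalisation without a chance of epimerisation, and a molecule of only 27 heavy atoms deserves a short route. The strategy rests on the C2–O1–C5 segment, a symmetric CH2–O–CH2 bridge between C3 and C4: once the two benzylic carbons are raised to the carboxylate level, C3 and C4 are the two α-carbons of a succinic ester and the bridge is a bis(halomethyl) ether.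

## Retrosynthetic reasoning

**Cut 1, the two CH2–aryl bonds of 15.** Both exocyclic C(sp3)–C(aryl) bonds are cut at once, giving the ditosylate 11 and two equivalents of the aryl Grignard reagent 13, made from the bromide 12. The cut is placed here because it respects the symmetry, and because the reacting carbons are CH2 groups one bond away from C3 and C4, so the stereocentres cannot be touched. It also keeps the electron-rich arenes out of every earlier step. Cutting C3–CH2 instead would require a stereoselective alkylation at an unactivated methine. The forward reaction has to achieve a twofold copper-catalysed sp3–sp2 coupling at primary, β-branched sulfonates without elimination.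

**Cut 2, functional-group changes from 11 back to 8.** The ditosylate 11 comes from the diol 9 by sulfonylation, and 9 from the diester 8 by hydride reduction. What is gained is that the carbons attached to C3 and C4 become ester carbonyls: this makes C3 and C4 enolisable and lets the ester alkoxy groups carry the chirality source. The forward reduction must be faster than α-deprotonation and releases the auxiliary 2 for recovery.

**Cut 3, the key disconnection of 8 at C2–C3 and C4–C5.** Removing the CH2–O–CH2 bridge as the bis-electrophile 5 leaves the succinate 4, which reacts as its dilithium bis-enolate 6. The first alkylation gives the monoenolate 7, and the second, intramolecular one closes the ring. This cut is preferred to any other because it forms the ring, two skeletal bonds and both stereocentres in one operation, and because the twofold symmetry of 6 and of 5 matches that of the product. The forward reaction has to deliver facial selectivity at C3 from the two menthyl groups and the trans relation at C4 from the ring closure, and must not leave excess base with the β-alkoxy ester product.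

**Cut 4, the ester C–O bonds of 4.** The diester 4 is assembled from succinic anhydride 1 and two equivalents of (+)-menthol 2 by acid-catalysed esterification; nothing stereochemical is at stake.

## Alternatives that were turned down

**Alternative 1:** The same two CH2–aryl bonds are disconnected, but by C–H functionalisation, so that the benzylic carbons are the methyl groups of a dimethylsuccinic acid derivative. In the forward key step (2S,3S)-2,3-dimethyl-N,N'-di(quinolin-8-yl)succinamide A2 would be heated with 4-iodo-1,2-dimethoxybenzene A3, Pd(OAc)2 and AgOAc. Each amide of A2 would direct palladation of the methyl group β to its carbonyl through a five-membered palladacycle, and two arylations by A3 would give (2S,3S)-2,3-bis(3,4-dimethoxybenzyl)-N,N'-di(quinolin-8-yl)succinamide A1.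

- For it: the stereocentres are present from the start, so no facial selectivity is needed; no organometallic nucleophile and no carcinogenic electrophile are used; β-methyl arylation of such bidentate amides is a well-developed reaction type.
- Against it: the step closes no ring, so in A1 two very robust amides must afterwards be cleaved, the carbons reduced and the ether closed, at least three further steps. Two bidentate amides on adjacent carbons can bind one palladium together and stall the cycle. Each new benzylic CH2 of A1 is a secondary β-C–H that can be arylated again by A3 still present. The stereocentres are α to carbonyls and sit hot with acetate, so epimerisation to the meso series threatens what was bought. A2 is not an article of commerce as a single enantiomer, so its carbon skeleton would first have to be resolved or made by asymmetric synthesis.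
- Comparison: this route is stronger on safety and on certainty of configuration at the outset. The chosen route offers ring and stereocentres in one step, five steps overall and a cheap recoverable auxiliary.

**Alternative 2:** The C3–C4 bond is disconnected together with a temporary bond from C3 to the benzylic carbon on C4, that is, a cyclopropane that is opened later. In the forward key step (E)-3-(3,4-dimethoxyphenyl)allyl 2-diazo-3-(3,4-dimethoxyphenyl)-3-oxopropanoate A5 would lose nitrogen on Cu(MeCN)4PF6 with a chiral bis(oxazoline) ligand. The copper carbene would add to the tethered E-alkene and give 1-(3,4-dimethoxybenzoyl)-6-exo-(3,4-dimethoxyphenyl)-3-oxabicyclo[3.1.0]hexan-2-one A4, closing lactone and cyclopropane together.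

- For it: the chirality source is catalytic; all 22 skeletal carbons are already in A5; the central C3–C4 bond is made directly; the alkene geometry is transferred stereospecifically.
- Against it: carbenes flanked by two acceptor groups are the least selective class for such copper catalysts, and the electron-rich arenes invite carbene attack on the ring. The end game from A4 is long: regioselective reductive opening of the cyclopropane, deoxygenation of the aryl ketone and reduction of the lactone carbonyl to CH2, four or more steps after about four to reach A5. The C3 centre, once α to two carbonyls, is fixed only by thermodynamic control.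
- Comparison: this route is stronger in using a catalyst instead of a stoichiometric auxiliary and in avoiding the carcinogen. The chosen route offers roughly half the step count, fewer redox corrections and full use of the symmetry.

**Alternative 3:** The two ring-to-benzylic-carbon bonds are disconnected on a preformed five-membered lactone whose C5 carries the chiral information as a menthyl acetal. In the forward key step the 2-lithio derivative of 2-(3,4-dimethoxyphenyl)-1,3-dithiane A8 would add 1,4 to (5S)-5-[(+)-menthyloxy]furan-2(5H)-one A7 anti to the menthyloxy group. The lactone enolate would then be trapped by 3,4-dimethoxybenzyl bromide A9 anti to the new substituent, giving all-trans 3-(3,4-dimethoxybenzyl)-4-[2-(3,4-dimethoxyphenyl)-1,3-dithian-2-yl]-5-[(+)-menthyloxy]dihydrofuran-2-one A6.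

- For it: both events are of well-established types with predictable substrate control, the assembly from A7, A8 and A9 is convergent, and this is arguably the most reliable key step of the four.
- Against it: no ring is formed, and the ring that is present in A6 must later be opened and closed again, because both the acetal carbon and the lactone carbonyl have to become CH2–O. The dithiane must be removed with a large excess of Raney Ni. About four steps follow the key step and three precede it, two for A7 and one for A8, so the route is close to eight steps with poor atom economy.
- Comparison: this route is stronger on precedent and on predictability of the stereochemical outcome. The chosen route offers five steps, no sulfur, and ring construction and stereocontrol in the same operation.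

Key step: step 2

Remark on the chemistry: 5 is assumed to be purchasable; it is a regulated human carcinogen to be handled only in a closed system and destroyed with aqueous ammonia. The sense of induction by the (+)-menthyl esters is assumed to follow the carbocyclic annulations.

## Route

Step 1
Reactants: 1 succinic anhydride; 2 (+)-menthol (2.1 equiv)
Product: 4 di-(+)-menthyl succinate, via mono-(+)-menthyl hydrogen succinate 3 (not isolated)
Conditions: p-TsOH·H2O (cat.), toluene, reflux, azeotropic removal of water; recrystallisation from MeOH
Reagents that add atoms: none
Why: Acid-catalysed opening of the anhydride by the first menthol gives the half ester 3, and Fischer esterification of its free acid with the second menthol is driven to completion by removal of water; the menthyl stereocentres are not involved and the diester is expected to crystallise.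

Step 2
Reactants: 4 di-(+)-menthyl succinate; 5 bis(chloromethyl) ether (1.0 equiv)
Product: 8 di-(+)-menthyl (3S,4S)-tetrahydrofuran-3,4-dicarboxylate, via dilithium bis-enolate 6 (not isolated), via chloromethoxymethyl monoenolate 7 (not isolated)
Conditions: lithium 2,2,6,6-tetramethylpiperidide (LiTMP, 2.0 equiv, from the amine and n-BuLi, THF, 0 °C), THF, −78 °C, 1 h; then 5 in THF added slowly, −78 °C; AcOH quench at −78 °C; recrystallisation
Reagents that add atoms: none
Why: Twofold deprotonation of 4 by the hindered, non-nucleophilic amide gives the extended dilithium bis-enolate 6; one enolate carbon displaces chloride from the very electrophilic α-chloro ether 5 in an intermolecular SN2 step (C2–C3), and the remaining enolate of 7 displaces the second chloride intramolecularly (C4–C5). The closest known reaction type is the annulation of dimenthyl succinate dianions with 1,ω-dihalides to trans-cycloalkane-1,2-dicarboxylates, here run with a dihalide that has an oxygen in its three-atom chain, together with the ordinary C-alkylation of lithium ester enolates by alkoxymethyl chlorides. The tetrahydrofuran closes in a 5-exo-tet mode with the enolate double bond exocyclic to the new ring, which is geometrically easy. C3 is set in the first alkylation by the two (+)-menthyl groups, which cover the same face of planar 6 so that 5 enters from the open face; since the (−)-menthyl esters give (1S,2S)-cycloalkanediesters and that spatial sense corresponds to (3R,4R) in the oxygen ring (C2, bearing oxygen, outranks C4), the (+)-menthyl ester should give (3S,4S). C4 is set in the ring closure, where the trans arrangement of the two ester groups avoids their eclipsing in the five-membered transition state and is also the sense that the menthyl group on the second enolate prefers. The step needs C- over O-alkylation, which a lithium enolate in THF without polar additives favours, and cyclisation over chain growth, which slow addition of exactly one equivalent of 5 and the fast five-membered closure secure. It also needs the absence of surplus base, since 8 is a β-alkoxy ester; exactly two equivalents of amide, a cold acidic quench and the poor orbital overlap of a reverse 5-endo-trig E1cB opening should protect the ring. Recrystallisation of the dimenthyl ester should remove minor diastereomers.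

Step 3
Reactants: 8 di-(+)-menthyl (3S,4S)-tetrahydrofuran-3,4-dicarboxylate
Product: 9 [(3R,4R)-tetrahydrofuran-3,4-diyl]dimethanol
Conditions: LiAlH4 (2.5 equiv), THF, 0 °C to reflux; then H2O, 15% aq. NaOH, H2O; filtration; menthol removed by hexane/water partition
Reagents that add atoms: none
Why: Hydride reduction of esters by LiAlH4 (acyl substitution, then aldehyde reduction) works on hindered menthyl esters at reflux and releases 2 for recovery; reduction is much faster than α-deprotonation, so C3 and C4 keep their spatial arrangement (the letters change from S to R only because the CIP priorities change).

Step 4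
Reactants: 9 [(3R,4R)-tetrahydrofuran-3,4-diyl]dimethanol
Product: 11 [(3S,4S)-tetrahydrofuran-3,4-diyl]bis(methylene) bis(4-methylbenzenesulfonate), via monotosylate 10 (not isolated)
Conditions: TsCl (2.5 equiv), Et3N, DMAP (cat.), CH2Cl2, 0 °C to rt
Reagents that add atoms: p-toluenesulfonyl chloride, Cc1ccc(cc1)S(Cl)(=O)=O
Why: Sulfonylation of primary alcohols under amine and DMAP catalysis; the trans arrangement keeps the monotosylate 10 from closing a second ether ring, because a trans-fused bicyclic bis-ether would be highly strained, so 10 goes on to 11, and no bond to a stereocentre is touched.

Step 5
Reactants: 11 [(3S,4S)-tetrahydrofuran-3,4-diyl]bis(methylene) bis(4-methylbenzenesulfonate); 12 4-bromo-1,2-dimethoxybenzene (5 equiv)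
Product: 15 (3S,4S)-3,4-bis(3,4-dimethoxybenzyl)tetrahydrofuran, via 3,4-dimethoxyphenylmagnesium bromide 13 (not isolated), via monoarylated monotosylate 14 (not isolated)
Conditions: 12, Mg, THF, reflux; then 11, Li2CuCl4 (5 mol %), THF, −78 °C to rt; aq. NH4Cl
Reagents that add atoms: none
Why: Copper-catalysed cross-coupling of a Grignard reagent with a primary alkyl tosylate: Li2CuCl4 is reduced to a monovalent arylcuprate, which displaces tosylate in an SN2-type oxidative addition to a trivalent copper species and forms the C(sp3)–C(aryl) bond by reductive elimination, twice in succession through 14. The reacting carbons are exocyclic CH2 groups, so C3 and C4 are untouched, and the methyl ethers and the ring ether are inert to the Grignard reagent.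

## Compound list

1 | succinic anhydride | O=C1CCC(=O)O1 | starting material
2 | (+)-menthol, (1S,2R,5S)-2-isopropyl-5-methylcyclohexanol | CC(C)[C@H]1CC[C@H](C)C[C@@H]1O | starting material
3 | mono-(+)-menthyl hydrogen succinate | CC(C)[C@H]1CC[C@H](C)C[C@@H]1OC(=O)CCC(=O)O | intermediate
4 | di-(+)-menthyl succinate | CC(C)[C@H]1CC[C@H](C)C[C@@H]1OC(=O)CCC(=O)O[C@H]1C[C@@H](C)CC[C@@H]1C(C)C | intermediate
5 | bis(chloromethyl) ether | ClCOCCl | starting material
6 | dilithium bis-enolate of 4 (1,4-bis(menthyloxy)buta-1,3-diene-1,4-diolate; enolate geometry left open) | CC(C)[C@H]1CC[C@H](C)C[C@@H]1OC(O[Li])=CC=C(O[Li])O[C@H]1C[C@@H](C)CC[C@@H]1C(C)C | intermediate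
7 | lithium enolate of di-(+)-menthyl (2S)-2-[(chloromethoxy)methyl]succinate | CC(C)[C@H]1CC[C@H](C)C[C@@H]1OC(=O)[C@H](COCCl)C=C(O[Li])O[C@H]1C[C@@H](C)CC[C@@H]1C(C)C | intermediate
8 | di-(+)-menthyl (3S,4S)-tetrahydrofuran-3,4-dicarboxylate (trans) | CC(C)[C@H]1CC[C@H](C)C[C@@H]1OC(=O)[C@@H]1COC[C@H]1C(=O)O[C@H]1C[C@@H](C)CC[C@@H]1C(C)C | intermediate
9 | [(3R,4R)-tetrahydrofuran-3,4-diyl]dimethanol (trans) | OC[C@@H]1COC[C@H]1CO | intermediate
10 | [(3S,4R)-4-(hydroxymethyl)tetrahydrofuran-3-yl]methyl 4-methylbenzenesulfonate | Cc1ccc(cc1)S(=O)(=O)OC[C@@H]1COC[C@H]1CO | intermediate
11 | [(3S,4S)-tetrahydrofuran-3,4-diyl]bis(methylene) bis(4-methylbenzenesulfonate) | Cc1ccc(cc1)S(=O)(=O)OC[C@@H]1COC[C@H]1COS(=O)(=O)c1ccc(C)cc1 | intermediate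
12 | 4-bromo-1,2-dimethoxybenzene | COc1ccc(Br)cc1OC | starting material
13 | 3,4-dimethoxyphenylmagnesium bromide | COc1ccc([Mg]Br)cc1OC | intermediate
14 | [(3S,4S)-4-(3,4-dimethoxybenzyl)tetrahydrofuran-3-yl]methyl 4-methylbenzenesulfonate | COc1ccc(C[C@@H]2COC[C@H]2COS(=O)(=O)c2ccc(C)cc2)cc1OC | intermediate
15 | (3S,4S)-3,4-bis(3,4-dimethoxybenzyl)tetrahydrofuran | COc1ccc(C[C@@H]2COC[C@H]2Cc2ccc(OC)c(OC)c2)cc1OC | target

## Step count and least certain steps

Total: 5 steps. Longest linear sequence: 5 steps (1 → 4 → 8 → 9 → 11 → 15); the Grignard reagent 13 is made within step 5.

**Step 2 (key step).** The most likely failure is poor facial selectivity in the first alkylation: the α-chloro ether reacts through an early, loose transition state with oxocarbenium character and may feel the menthyl shielding less than an alkyl bromide would. Further risks are O-alkylation of the enolate by this hard electrophile, chain growth instead of ring closure, consumption of the electrophile by the liberated hindered amine, and base-induced opening of the β-alkoxy ester if any amide is left over.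

Fallback, from 2 back to 8: the two ring C–C bonds are made by cycloaddition instead of enolate alkylation. Fumaric acid is esterified with 2 (p-TsOH, toluene, water removal) to di-(+)-menthyl fumarate F1. F1 is then treated with chloromethyl (trimethylsilyl)methyl ether (C[Si](C)(C)COCCl) and CsF in MeCN. Fluoride-induced 1,3-elimination generates the parent carbonyl ylide, whose suprafacial [3+2] addition to the E-alkene of F1 fixes the trans relation. Little facial bias is to be expected, so 8 would have to be separated by crystallisation or chromatography from its diastereomer, di-(+)-menthyl (3R,4R)-tetrahydrofuran-3,4-dicarboxylate F2. Because 8 and F2 differ as diastereomers, the menthyl groups then serve only as a resolving handle. The route is rejoined at 8.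

**Step 5.** The most likely failure is an incomplete second coupling, accompanied by elimination or reduction at the tosylate carbons and by biaryl formation that drains the Grignard reagent. The cause is that SN2-type attack of a bulky arylcuprate on a CH2 group next to a ring methine is slow and becomes slower once the first aryl group is in place; attack of the Grignard reagent at sulfur is a further drain.

Fallback, from 11 back to 15, with the polarity reversed: NaI in acetone converts 11 into (3S,4S)-3,4-bis(iodomethyl)tetrahydrofuran F3. Activated Zn dust in DMA inserts into both C–I bonds of F3 to give the bis(iodozinc) reagent [(3S,4S)-tetrahydrofuran-3,4-diylbis(methylene)]bis(iodozinc) F4. F4 is joined to 12 in a twofold Negishi coupling with Pd(OAc)2 and SPhos in THF, giving 15 directly.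

**Step 3.** The most likely failure is loss of material during isolation, because the diol is small and fully water-miscible, adsorbs on aluminium hydroxide and has to be separated from two equivalents of menthol. Incomplete reduction of the hindered esters is a second risk.

Fallback, from 8 back to 9: the auxiliary is removed before the reduction. Saponification of 8 with KOH in aqueous MeOH, extraction of the menthol from the alkaline solution with hexane and acidification with HCl give (3S,4S)-tetrahydrofuran-3,4-dicarboxylic acid F5. Reduction of F5 with BH3·SMe2 in THF, a MeOH quench and co-evaporation of the boron as volatile trimethyl borate lead to 9 without any aqueous extraction of the diol.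

## Further compounds

F1 | step 2 | di-(+)-menthyl fumarate | CC(C)[C@H]1CC[C@H](C)C[C@@H]1OC(=O)/C=C/C(=O)O[C@H]1C[C@@H](C)CC[C@@H]1C(C)C
F2 | step 2 | di-(+)-menthyl (3R,4R)-tetrahydrofuran-3,4-dicarboxylate | CC(C)[C@H]1CC[C@H](C)C[C@@H]1OC(=O)[C@H]1COC[C@@H]1C(=O)O[C@H]1C[C@@H](C)CC[C@@H]1C(C)C
F3 | step 5 | (3S,4S)-3,4-bis(iodomethyl)tetrahydrofuran | IC[C@@H]1COC[C@H]1CI
F4 | step 5 | [(3S,4S)-tetrahydrofuran-3,4-diylbis(methylene)]bis(iodozinc) | I[Zn]C[C@@H]1COC[C@H]1C[Zn]I
F5 | step 3 | (3S,4S)-tetrahydrofuran-3,4-dicarboxylic acid | OC(=O)[C@@H]1COC[C@H]1C(=O)O
A1 | alternative 1 | (2S,3S)-2,3-bis(3,4-dimethoxybenzyl)-N,N'-di(quinolin-8-yl)succinamide | O=C(Nc1cccc2cccnc12)[C@@H](Cc1ccc(OC)c(OC)c1)[C@H](Cc1ccc(OC)c(OC)c1)C(=O)Nc1cccc2cccnc12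
A2 | alternative 1 | (2S,3S)-2,3-dimethyl-N,N'-di(quinolin-8-yl)succinamide | O=C(Nc1cccc2cccnc12)[C@@H](C)[C@H](C)C(=O)Nc1cccc2cccnc12
A3 | alternative 1 | 4-iodo-1,2-dimethoxybenzene | COc1ccc(I)cc1OC
A4 | alternative 2 | 1-(3,4-dimethoxybenzoyl)-6-exo-(3,4-dimethoxyphenyl)-3-oxabicyclo[3.1.0]hexan-2-one | O=C1OC[C@H]2[C@H](c3ccc(OC)c(OC)c3)[C@@]12C(=O)c1ccc(OC)c(OC)c1
A5 | alternative 2 | (E)-3-(3,4-dimethoxyphenyl)allyl 2-diazo-3-(3,4-dimethoxyphenyl)-3-oxopropanoate | COc1ccc(/C=C/COC(=O)C(=[N+]=[N-])C(=O)c2ccc(OC)c(OC)c2)cc1OC
A6 | alternative 3 | all-trans 3-(3,4-dimethoxybenzyl)-4-[2-(3,4-dimethoxyphenyl)-1,3-dithian-2-yl]-5-[(+)-menthyloxy]dihydrofuran-2-one | O=C1O[C@H](O[C@H]2C[C@@H](C)CC[C@@H]2C(C)C)[C@@H](C2(c3ccc(OC)c(OC)c3)SCCCS2)[C@@H]1Cc1ccc(OC)c(OC)c1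
A7 | alternative 3 | (5S)-5-[(+)-menthyloxy]furan-2(5H)-one | O=C1O[C@H](O[C@H]2C[C@@H](C)CC[C@@H]2C(C)C)C=C1
A8 | alternative 3 | 2-(3,4-dimethoxyphenyl)-1,3-dithiane | COc1ccc(C2SCCCS2)cc1OC
A9 | alternative 3 | 3,4-dimethoxybenzyl bromide | COc1ccc(CBr)cc1OC
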